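**Compound numbering used throughout:** 1 4-(benzyloxy)benzyl chloride; 2 triphenylphosphine; 3 phosphonium salt; 4 2-hydroxy-3,4-dimethoxybenzaldehyde; 5 ylide; 6 stilbene phenol; 7 2-fluorobenzaldehyde; 8 stilbene aldehyde; 9 tosyl enamide; 10 nitrile; 11 stilbene acid; 12 bibenzyl phenol acid; 13 2-fluoro-6-methoxybenzaldehyde; 14 aldehyde acid; 15 aryl formate; 16 hydroxy acid; 17 macrolactone; 18 keto macrocycle; 19 trimethyl ether macrocycle; 20 target.

## Analysis of the target

Compound 20 is a macrocyclic bis(bibenzyl). Four benzene rings A–D are joined into one 17-membered ring by two diaryl ether oxygens (ring A–O–ring B, ring C–O–ring D) and two ethano bridges (ring B–CH2CH2–ring C, ring D–CH2CH2–ring A). Ring A is numbered here so that C-1 carries the bridge to ring D, C-3 the oxygen to ring B, and C-4 and C-5 the two hydroxyls. Ring B is para-linked; ring C carries its bridge at C-1, the oxygen to ring D at C-2 and hydroxyls at C-3 and C-4; ring D is a plain ortho-linked benzene ring. There is no stereocentre and no atropisomerism is specified, so nothing has to be controlled stereochemically. The sensitive groups are the two catechols, which oxidise readily in air and base and are therefore kept as methyl ethers until the last step. The difficulty lies in closing the 17-membered ring, usually through a C–C bond, and in making two diaryl ethers beside other oxygen substituents while six oxygens on rings A and C stay distinguishable. The strategy rests on ring A: C-1 is para to the C-4 oxygen, and both carbons ortho to that oxygen are occupied (C-3 by the aryloxy group, C-5 by the second oxygen). The C-1–CH2 bond is therefore the bond a para acyl shift from the C-4 oxygen would form, and the ring D end of that bridge has the carbon skeleton of an arylacetic acid.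

## Retrosynthetic reasoning

**20 from 19.** The three O–methyl bonds on ring A C-5 and ring C C-3/C-4 are cut last. Methyl ethers survive every earlier step, including the Lewis-acid step, and the air-sensitive catechols then appear only at the end. The forward step is a Lewis-acid ether cleavage that leaves the diaryl ethers intact.

**19 from 18.** The benzylic CH2 on ring A C-1 is traced back to a ketone. That carbonyl is what an acyl shift leaves behind. Because it sits para to a free hydroxyl on an electron-rich ring, it is the kind of aryl ketone that silane/acid ionic hydrogenation takes down to methylene.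

**18 from 17 (strategic disconnection).** The bond between ring A C-1 and the carbonyl carbon is cut and the acyl group is reattached to the ring A C-4 oxygen. This turns a macrocyclic C–C bond into an ester bond: 17 is a 17-membered aryl arylacetate lactone. The gain is that the ring is closed through an easy C–O bond and the hard C–C bond then forms inside an existing ring. The forward step must move the acyl group from oxygen to the para carbon only.

**17 from 16.** The lactone C–O bond is cut to the hydroxy acid 16. Forward, this is a macrolactonisation onto a phenol flanked by OMe and OAr.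

**16 from 14.** The ring A C-4 oxygen is traced back to a formyl group (peracid oxidation via formate 15). The formyl group does two jobs: it activates the neighbouring fluorine for ether formation and then becomes the phenol.

**14 from 12 and 13.** The ring A–O–ring B bond is cut at ring A. The ring B phenol of 12 displaces the fluoride of 13, which is ortho to the formyl group. At this stage 12 has no other aldehyde and only one phenol, so there is no selectivity issue.

**12 from 11.** The bridge between rings B and C is traced back to a stilbene and the ring B phenol to its benzyl ether. One hydrogenation does both.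

**11 from 8 (via 10 and 9).** The arylacetic acid on ring D is traced back by one carbon to the benzaldehyde 8, through the nitrile 10. The homologation avoids oxidants, so the stilbene and benzyl ether are untouched.

**8 from 6 and 7.** The ring C–O–ring D bond is cut at ring D. The single free phenol of 6 displaces the fluoride of 7. The ring D aldehyde is then consumed (homologated) before the ring A aldehyde of 13 is introduced, so no intermediate ever carries two formyl groups.

**6 from 3 (via 5) and 4; 3 from 1 and 2.** The stilbene C=C is cut by a Wittig disconnection. The aldehyde 4 is used with its phenol free, so no protecting group is spent on ring C. The ring B oxygen comes in already benzylated in 1.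

## Alternatives that were turned down

**Alternative 1:** Ring B is not brought in as an arene but assembled in the ring-closing step by cutting two of its C–C bonds. Forward, an open-chain precursor with a buta-1,3-dien-2-yl ether on the ring A C-3 oxygen and a terminal alkyne at the end of the ring C side chain would undergo a [4+2] cycloaddition under CoBr2(dppe)/Zn/ZnI2, giving A1, in which ring B is a 1-aryloxy-4-alkylcyclohexa-1,4-diene. Dehydrogenation and cleavage of four methyl ethers would follow.
- For it: two C–C bonds, a six-membered ring and the macrocycle form in one catalytic, neutral step. The para regiochemistry that the cobalt/dppe system gives with 2-substituted dienes and terminal alkynes is the one required. The ring A–O–ring B ether needs no activating group. On bond economy in the key step it is stronger than the chosen route.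
- Against it: the dienyl aryl ether is an acid-labile enol ether that is awkward to install on a phenol and must survive ZnI2. The cycloaddition must run in a bridging intramolecular mode at high dilution, where alkyne cyclotrimerisation and diene dimerisation compete. A1 is itself an enol ether, and its hydrolysis before aromatisation would break the ring A–O–ring B link. The ring D–ring A bridge and the ring C–O–ring D ether still need conventional steps, so nothing is saved overall.
- Comparison: the macrocyclising mode is as unprecedented as the chosen key step. The chosen route offers instead a precursor made entirely from bought arenes by SNAr, Wittig and lactonisation, so its risk is confined to one step.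

**Alternative 2:** The ring C–O–ring D bond is cut with ring D at the cyclohexenone oxidation level. Forward, the ring C phenoxide would add to the β-carbon of a 2-alkyl-3-chlorocyclohex-2-enone and expel chloride, closing the macrocycle as the vinylogous ester A2.
- For it: addition–elimination at a β-chloroenone is mild and well known intermolecularly. It needs no SNAr activation or copper, and closing through a C–O bond is as easy as the chosen lactonisation. On precedent for the ring-closing reaction type it is the stronger.
- Against it: ring D of the target is a benzene ring with no oxygen except the ether. A2 therefore has a carbonyl oxygen that must be removed while two double bonds are added and the aryloxy group is kept. Vinylogous esters tend to lose their alkoxy or aryloxy group after 1,2-reduction and acid treatment, which here would reopen the macrocycle. A deoxygenative aromatisation through a sulfonylhydrazone and a diene would be several uncertain late steps. The 2-alkyl group also lowers the electrophilicity of the β-carbon, and the 2-(arylethyl)cyclohexane-1,3-dione must be built first.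
- Comparison: the chosen route also leaves a carbonyl after the key step, but it is removed in one ionic hydrogenation, and all four rings are aromatic from the start.

**Alternative 3:** The ring A C-3–O bond is cut by a biomimetic oxidative phenol coupling. Forward, Tl(NO3)3 (trivalent thallium) would oxidise a 2,6-dibromophenol on ring A, the 2,6-dichlorophenol oxygen of ring B would attack the bromine-bearing ortho carbon, and zinc reduction of the dienone would give A3.
- For it: this is the only one of the four strategies whose ring-closing reaction type is established for macrocyclic diaryl ethers. It follows the likely biogenesis and needs no activating group. On precedent it is clearly stronger than the chosen key step.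
- Against it: it uses stoichiometric, highly toxic Tl(NO3)3. Four halogens must be placed selectively on two similar para-alkylphenols, which forces the two phenols to be differentiated and both bridges to be hydrogenated before halogenation. In A3 the surviving ring A bromine sits where the target has a hydroxyl, so it must be converted to oxygen beside a free phenol, the two chlorines removed, and the ring C ethers cleaved. That is at least three or four steps after cyclisation, against two in the chosen route.
- Comparison: the chosen route accepts an untested key step in exchange for a halogen-free, thallium-free sequence with a short endgame.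

Key step: step 10

Assumption: the Wittig step gives an E/Z mixture of stilbenes; both isomers are carried on together and converge in step 6, and the E isomer is the one drawn for 6, 8, 9, 10 and 11.

## Route

Step 1
Reactants: 1 4-(benzyloxy)benzyl chloride; 2 triphenylphosphine
Product: 3 [4-(benzyloxy)benzyl]triphenylphosphonium chloride
Conditions: toluene, reflux
Reagents that add atoms: none
Why: SN2 quaternisation of a benzylic chloride by the phosphine; the salt should precipitate from toluene.

Step 2
Reactants: 3 [4-(benzyloxy)benzyl]triphenylphosphonium chloride; 4 2-hydroxy-3,4-dimethoxybenzaldehyde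
Product: 6 6-{2-[4-(benzyloxy)phenyl]ethenyl}-2,3-dimethoxyphenol (E/Z mixture), via phosphorus ylide 5 (not isolated)
Conditions: KOtBu (2.2 equiv), THF, 0 °C → reflux
Reagents that add atoms: none
Why: Wittig olefination with a semi-stabilised benzylic ylide; the second equivalent of base turns the phenol into its phenoxide so that it does not quench the ylide, and the alkene geometry is irrelevant because the bond is hydrogenated in step 6.

Step 3
Reactants: 6 6-{2-[4-(benzyloxy)phenyl]ethenyl}-2,3-dimethoxyphenol; 7 2-fluorobenzaldehyde
Product: 8 2-(6-{2-[4-(benzyloxy)phenyl]ethenyl}-2,3-dimethoxyphenoxy)benzaldehyde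
Conditions: K2CO3, DMF, 130 °C
Reagents that add atoms: none
Why: SNAr through a Meisenheimer adduct stabilised by the ortho formyl group, with fluoride as leaving group; 6 has only one free phenol, so only the ring C–O–ring D ether can form.

Step 4
Reactants: 8 2-(6-{2-[4-(benzyloxy)phenyl]ethenyl}-2,3-dimethoxyphenoxy)benzaldehyde
Product: 10 [2-(6-{2-[4-(benzyloxy)phenyl]ethenyl}-2,3-dimethoxyphenoxy)phenyl]acetonitrile, via tosyl enamide 9 (not isolated)
Conditions: TosMIC, KOtBu, DME, −40 °C; then MeOH, reflux
Reagents that add atoms: tosylmethyl isocyanide (TosMIC), [C-]#[N+]CS(=O)(=O)c1ccc(C)cc1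
Why: van Leusen reductive cyanation: the TosMIC anion adds to the aldehyde, the oxazoline opens to the N-formyl tosyl enamine 9, and methanolysis of the formyl group with loss of sulfinate gives the one-carbon-longer nitrile without any oxidant.

Step 5
Reactants: 10 [2-(6-{2-[4-(benzyloxy)phenyl]ethenyl}-2,3-dimethoxyphenoxy)phenyl]acetonitrile
Product: 11 [2-(6-{2-[4-(benzyloxy)phenyl]ethenyl}-2,3-dimethoxyphenoxy)phenyl]acetic acid
Conditions: KOH, EtOH/H2O, reflux, N2; then aq. HCl
Reagents that add atoms: water, O; potassium hydroxide, [K+].[OH-]
Why: base hydrolysis of an arylacetonitrile to the carboxylate; the stilbene, benzyl ether, methyl ethers and diaryl ether are all stable to hot hydroxide, and exclusion of air protects the benzylic carbanion.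

Step 6
Reactants: 11 [2-(6-{2-[4-(benzyloxy)phenyl]ethenyl}-2,3-dimethoxyphenoxy)phenyl]acetic acid
Product: 12 (2-{6-[2-(4-hydroxyphenyl)ethyl]-2,3-dimethoxyphenoxy}phenyl)acetic acid
Conditions: H2 (1 atm), 10% Pd/C, EtOAc/EtOH, rt
Reagents that add atoms: none
Why: catalytic hydrogenation saturates the stilbene (both isomers) and hydrogenolyses the benzyl ether in one operation, freeing the ring B phenol as the only phenol in the molecule.

Step 7
Reactants: 12 (2-{6-[2-(4-hydroxyphenyl)ethyl]-2,3-dimethoxyphenoxy}phenyl)acetic acid; 13 2-fluoro-6-methoxybenzaldehyde
Product: 14 {2-[6-(2-{4-[2-formyl-3-methoxyphenoxy]phenyl}ethyl)-2,3-dimethoxyphenoxy]phenyl}acetic acid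
Conditions: K2CO3 (3.5 equiv), DMF, 120 °C; then aq. HCl
Reagents that add atoms: none
Why: SNAr of the unhindered para-alkyl phenoxide on the fluoride ortho to the formyl group; the acid is present as its carboxylate, which is neither a competent nucleophile here nor enolisable by carbonate.

Step 8
Reactants: 14 {2-[6-(2-{4-[2-formyl-3-methoxyphenoxy]phenyl}ethyl)-2,3-dimethoxyphenoxy]phenyl}acetic acid
Product: 16 {2-[6-(2-{4-[2-hydroxy-3-methoxyphenoxy]phenyl}ethyl)-2,3-dimethoxyphenoxy]phenyl}acetic acid, via aryl formate 15 (not isolated)
Conditions: mCPBA, CH2Cl2, 0 °C → rt; then NaOH, MeOH/H2O, rt; aq. HCl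
Reagents that add atoms: 3-chloroperoxybenzoic acid (mCPBA), OOC(=O)c1cccc(Cl)c1
Why: Baeyer–Villiger (Dakin-type) oxidation: in the Criegee adduct the 2,6-dioxygenated aryl group migrates in preference to hydrogen, giving formate 15, which is saponified to the phenol.

Step 9
Reactants: 16 {2-[6-(2-{4-[2-hydroxy-3-methoxyphenoxy]phenyl}ethyl)-2,3-dimethoxyphenoxy]phenyl}acetic acid
Product: 17 17-membered aryl arylacetate macrolactone (the ring A C-4 oxygen of 16 acylated by its own ring D acetic acid group)
Conditions: 2-methyl-6-nitrobenzoic anhydride (MNBA), DMAP (3 equiv), CH2Cl2, rt, slow addition (final 1 mM)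
Reagents that add atoms: none
Why: Shiina macrolactonisation: the mixed anhydride transfers the arylacetyl group to DMAP and the acylpyridinium acylates the phenol; the seco acid is pre-bent by three ortho-linked rings and the 17-membered ring is unstrained.

Step 10
Reactants: 17 17-membered aryl arylacetate macrolactone
Product: 18 macrocyclic para-hydroxy deoxybenzoin (ketone carbon on ring A C-1, CH2 on ring D, ring A C-4 hydroxyl free)
Conditions: BF3·OEt2 (10 equiv), ClCH2CH2Cl (2 mM), 80 °C; aq. NaHCO3
Reagents that add atoms: none
Why: Proposed new method: BF3 binds the lactone carbonyl and ionises the acyl–oxygen bond, giving an arylacetyl cation that stays tethered and ion-paired to the ring A aryloxytrifluoroborate; the cation attacks ring A C-1, para to the boron-bound oxygen, and proton loss followed by work-up gives the para-hydroxy ketone. The closest known reaction type is the Lewis-acid Fries rearrangement of aryl arylacetates, together with the BF3·OEt2 condensation of phenols with arylacetic acids, both giving hydroxydeoxybenzoins; neither has been run across a macrocycle. The new 17-membered carbocycle closes by electrophilic aromatic substitution (C-acylation of what becomes a meta-bridged ring A) as the 17-membered lactone opens, so the step is a ring-to-ring isomerisation. No stereocentre is formed. The step needs acylation at C-1 and not at ring A C-2 or C-6, ring B or ring C: both carbons ortho to the leaving oxygen carry substituents (OMe and OAr), so an ortho shift is excluded, and C-1 is the only carbon conjugated with the anionic boron-bound oxygen and is flanked by two hydrogens, whereas C-2 and C-6 each lie next to a substituent. Ring C has no free carbon ortho to its ether oxygen, so a dibenzoxepinone-type closure is blocked, and its two remaining carbons would require 8- or 9-membered bridged rings; ring B carries only one oxygen and is less nucleophilic. High dilution suppresses intermolecular acyl transfer.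

Step 11
Reactants: 18 macrocyclic para-hydroxy deoxybenzoin
Product: 19 tri-O-methyl ether of the target (ring A C-5 and ring C C-3/C-4 methoxy, ring A C-4 hydroxyl free, CH2CH2 bridge between rings D and A)
Conditions: Et3SiH (5 equiv), CF3CO2H, rt → 50 °C
Reagents that add atoms: none
Why: ionic hydrogenation: the protonated ketone takes hydride from the silane, the resulting benzylic alcohol ionises to a cation stabilised by the para hydroxyl, and a second hydride gives the methylene group.

Step 12
Reactants: 19 tri-O-methyl ether of the target
Product: 20 CNP0114693.0 (target)
Conditions: BBr3 (8 equiv), CH2Cl2, −78 °C → rt; then H2O, 0 °C, under argon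
Reagents that add atoms: none
Why: Lewis-acid cleavage of aryl methyl ethers: bromide attacks the methyl group of each boron-complexed ether; diaryl ethers have no sp3 carbon on oxygen and are left intact, and work-up under argon protects the catechols.

## Compound list

1 | 4-(benzyloxy)benzyl chloride | ClCc1ccc(OCc2ccccc2)cc1 | starting material
2 | triphenylphosphine | c1ccc(cc1)P(c1ccccc1)c1ccccc1 | starting material
3 | [4-(benzyloxy)benzyl]triphenylphosphonium chloride | [Cl-].c1ccc(cc1)COc1ccc(C[P+](c2ccccc2)(c2ccccc2)c2ccccc2)cc1 | intermediate
4 | 2-hydroxy-3,4-dimethoxybenzaldehyde | COc1ccc(C=O)c(O)c1OC | starting material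
5 | [4-(benzyloxy)benzylidene]triphenylphosphorane (ylide) | c1ccc(cc1)COc1ccc(C=P(c2ccccc2)(c2ccccc2)c2ccccc2)cc1 | intermediate
6 | 6-{2-[4-(benzyloxy)phenyl]ethenyl}-2,3-dimethoxyphenol (E/Z mixture, E drawn) | COc1ccc(/C=C/c2ccc(OCc3ccccc3)cc2)c(O)c1OC | intermediate
7 | 2-fluorobenzaldehyde | O=Cc1ccccc1F | starting material
8 | 2-(6-{2-[4-(benzyloxy)phenyl]ethenyl}-2,3-dimethoxyphenoxy)benzaldehyde (E/Z mixture, E drawn) | COc1ccc(/C=C/c2ccc(OCc3ccccc3)cc2)c(Oc2ccccc2C=O)c1OC | intermediate
9 | N-{2-[2-(6-{2-[4-(benzyloxy)phenyl]ethenyl}-2,3-dimethoxyphenoxy)phenyl]-1-tosylethenyl}formamide (enamide geometry undefined) | COc1ccc(/C=C/c2ccc(OCc3ccccc3)cc2)c(Oc2ccccc2C=C(NC=O)S(=O)(=O)c2ccc(C)cc2)c1OC | intermediate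
10 | [2-(6-{2-[4-(benzyloxy)phenyl]ethenyl}-2,3-dimethoxyphenoxy)phenyl]acetonitrile (E/Z mixture, E drawn) | COc1ccc(/C=C/c2ccc(OCc3ccccc3)cc2)c(Oc2ccccc2CC#N)c1OC | intermediate
11 | [2-(6-{2-[4-(benzyloxy)phenyl]ethenyl}-2,3-dimethoxyphenoxy)phenyl]acetic acid (E/Z mixture, E drawn) | COc1ccc(/C=C/c2ccc(OCc3ccccc3)cc2)c(Oc2ccccc2CC(=O)O)c1OC | intermediate
12 | (2-{6-[2-(4-hydroxyphenyl)ethyl]-2,3-dimethoxyphenoxy}phenyl)acetic acid | COc1ccc(CCc2ccc(O)cc2)c(Oc2ccccc2CC(=O)O)c1OC | intermediate
13 | 2-fluoro-6-methoxybenzaldehyde | COc1cccc(F)c1C=O | starting material
14 | {2-[6-(2-{4-[2-formyl-3-methoxyphenoxy]phenyl}ethyl)-2,3-dimethoxyphenoxy]phenyl}acetic acid | COc1cccc(Oc2ccc(CCc3ccc(OC)c(OC)c3Oc3ccccc3CC(=O)O)cc2)c1C=O | intermediate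
15 | {2-[6-(2-{4-[2-(formyloxy)-3-methoxyphenoxy]phenyl}ethyl)-2,3-dimethoxyphenoxy]phenyl}acetic acid | COc1cccc(Oc2ccc(CCc3ccc(OC)c(OC)c3Oc3ccccc3CC(=O)O)cc2)c1OC=O | intermediate
16 | {2-[6-(2-{4-[2-hydroxy-3-methoxyphenoxy]phenyl}ethyl)-2,3-dimethoxyphenoxy]phenyl}acetic acid | COc1cccc(Oc2ccc(CCc3ccc(OC)c(OC)c3Oc3ccccc3CC(=O)O)cc2)c1O | intermediate
17 | 17-membered aryl arylacetate macrolactone | COc1cccc2c1OC(=O)Cc1ccccc1Oc1c(OC)c(OC)ccc1CCc1ccc(O2)cc1 | intermediate
18 | macrocyclic para-hydroxy deoxybenzoin | COc1cc2cc(c1O)Oc1ccc(cc1)CCc1ccc(OC)c(OC)c1Oc1ccccc1CC2=O | intermediate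
19 | tri-O-methyl ether of the target | COc1cc2cc(c1O)Oc1ccc(cc1)CCc1ccc(OC)c(OC)c1Oc1ccccc1CC2 | intermediate
20 | CNP0114693.0 | Oc1cc2cc(c1O)Oc1ccc(cc1)CCc1ccc(O)c(O)c1Oc1ccccc1CC2 | target

## Step count and uncertain steps

Total: 12 steps. Longest linear sequence: 12 steps (1 to 20); 11 steps counted from 4.

**Step 10 (key step, proposed new method).** Several things could go wrong.
- The acyl group could be delivered to the wrong carbon. After ionisation the ring A methoxy group competes with the boron-bound oxygen as a director, and the tether can reach ring A C-2 (para to OMe, 16-membered ring), ring A C-6 (18-membered ring) or ring B (12-membered ring).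
- Acyl transfer between molecules could give oligomers.
- The arylacetyl cation could lose CO to an ortho-aryloxybenzyl cation, which would then alkylate an arene.
- The lactone may simply not ionise at temperatures the substrate tolerates.

Fallback by known chemistry: close the ring at the ring D–ring A bridge by an intramolecular Wittig reaction. The fallback sets out from 8 and returns at 19. NaBH4 (MeOH/THF, 0 °C) reduces 8 to the ring D benzylic alcohol F1. Hydrogenation (H2, Pd/C, EtOAc, neutral, stopped after uptake) saturates the stilbene and removes the benzyl group to give the bibenzyl phenol alcohol F2. Ullmann ether coupling (CuI, N,N-dimethylglycine, Cs2CO3, dioxane, 100 °C) of F2 with 4-(benzyloxy)-3-bromo-5-methoxybenzaldehyde F3 (from 5-bromovanillin and benzyl bromide) gives the ring A aldehyde F4, which already has the formyl carbon para to the protected central oxygen. PPh3·HBr (MeCN, reflux) converts the benzylic alcohol into the phosphonium bromide F5. NaOMe in CH2Cl2 at high dilution closes the macrocyclic stilbene F6. Hydrogenation (H2, Pd/C) saturates the new alkene and removes the benzyl ether, giving 19.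

**Step 9.** The flanked phenol is acylated slowly, so the activated arylacetic acid may instead acylate another molecule (diolide and oligomers) or form a ketene that dimerises. Fallback: skip the lactone and cyclise the hydroxy acid 16 directly by dehydrative C-acylation at high dilution in BF3·OEt2 or in P2O5/MeSO3H. This is the intramolecular form of the established condensation of phenols with arylacetic acids. It sets out from 16 and returns at 18, and makes no new compound.

**Step 2.** The aldehyde of 4 is deactivated as its phenoxide (ortho O−, para OMe), and any unneutralised phenol quenches the ylide, so conversion may be poor. Fallback: make the ether first, with a nitrile as masked aldehyde. The fallback sets out from 4 and returns at 8. SNAr of 4 with 2-fluorobenzonitrile (K2CO3, DMF, 110 °C) gives 2-(6-formyl-2,3-dimethoxyphenoxy)benzonitrile F7. Wittig reaction with 5 (from 3, KOtBu, THF) gives the stilbene nitrile F8, now without a free phenol. iBu2AlH (toluene, −78 °C; aq. HCl) reduces the nitrile to the aldehyde 8. This costs one extra step and bypasses step 3 as well.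

**Step 11.** The carbonyl of 18 is a vinylogous acid and a poor hydride acceptor, so reduction may stall. Alternatively, the benzylic cation may be trapped by a neighbouring arene before the silane delivers hydride. Fallback: reduce in two stages. NaBH4 (MeOH, rt) gives the benzylic alcohol F9 (racemic), and hydrogenolysis of this para-hydroxybenzylic alcohol (H2, Pd/C, EtOAc with a little AcOH) gives 19. It sets out from 18 and returns at 19.

## Further compounds

F1 | step 10 | [2-(6-{2-[4-(benzyloxy)phenyl]ethenyl}-2,3-dimethoxyphenoxy)phenyl]methanol (E/Z mixture, E drawn) | COc1ccc(/C=C/c2ccc(OCc3ccccc3)cc2)c(Oc2ccccc2CO)c1OC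
F2 | step 10 | 4-(2-{2-[2-(hydroxymethyl)phenoxy]-3,4-dimethoxyphenyl}ethyl)phenol | COc1ccc(CCc2ccc(O)cc2)c(Oc2ccccc2CO)c1OC
F3 | step 10 | 4-(benzyloxy)-3-bromo-5-methoxybenzaldehyde | O=Cc1cc(Br)c(OCc2ccccc2)c(OC)c1
F4 | step 10 | 4-(benzyloxy)-3-[4-(2-{2-[2-(hydroxymethyl)phenoxy]-3,4-dimethoxyphenyl}ethyl)phenoxy]-5-methoxybenzaldehyde | O=Cc1cc(OC)c(OCc2ccccc2)c(Oc2ccc(CCc3ccc(OC)c(OC)c3Oc3ccccc3CO)cc2)c1
F5 | step 10 | {2-[6-(2-{4-[2-(benzyloxy)-5-formyl-3-methoxyphenoxy]phenyl}ethyl)-2,3-dimethoxyphenoxy]benzyl}triphenylphosphonium bromide | [Br-].O=Cc1cc(OC)c(OCc2ccccc2)c(Oc2ccc(CCc3ccc(OC)c(OC)c3Oc3ccccc3C[P+](c3ccccc3)(c3ccccc3)c3ccccc3)cc2)c1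
F6 | step 10 | macrocyclic stilbene with CH=CH between rings D and A, ring A C-4 benzyl ether (E/Z mixture, Z drawn) | C1Cc2ccc(OC)c(OC)c2Oc2ccccc2/C=C\c2cc(OC)c(OCc3ccccc3)c(c2)Oc2ccc1cc2
F0 | step 9 | none | none
F7 | step 2 | 2-(6-formyl-2,3-dimethoxyphenoxy)benzonitrile | COc1ccc(C=O)c(Oc2ccccc2C#N)c1OC
F8 | step 2 | 2-(6-{2-[4-(benzyloxy)phenyl]ethenyl}-2,3-dimethoxyphenoxy)benzonitrile (E/Z mixture, E drawn) | COc1ccc(/C=C/c2ccc(OCc3ccccc3)cc2)c(Oc2ccccc2C#N)c1OC
F9 | step 11 | macrocyclic benzylic alcohol from reduction of 18 (racemic) | COc1cc2cc(c1O)Oc1ccc(cc1)CCc1ccc(OC)c(OC)c1Oc1ccccc1CC2O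
A1 | alternative 1 | macrocycle with ring B as a 1-aryloxy-4-alkylcyclohexa-1,4-diene (tetramethyl ether) | COc1cc2cc(c1OC)OC1=CCC(=CC1)CCc1ccc(OC)c(OC)c1Oc1ccccc1CC2
A2 | alternative 2 | macrocyclic 3-aryloxy-2-alkylcyclohex-2-enone (tetramethyl ether) | O=C1CCCC2=C1CCc1cc(OC)c(OC)c(c1)Oc1ccc(cc1)CCc1ccc(OC)c(OC)c1O2
A3 | alternative 3 | bromo dichloro macrocyclic diaryl ether (ring A phenol free, ring C dimethyl ether) | Oc1c(Br)cc2cc1Oc1c(Cl)cc(cc1Cl)CCc1ccc(OC)c(OC)c1Oc1ccccc1CC2
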